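**Plan**
- Retrosynthesis: the three benzyl–oxygen bonds are cut first, then ring C at C2=C3 (ester Wittig), then O1–C2 as an aryl ester C–O bond, then P–C3 and the C4–C4a Friedel–Crafts bond of ring A.
- Enabling feature: O1–C2 of ring C is an enol-ether bond, so it can be made beforehand as an ester between the ring B acid and the single free ring A hydroxyl (on C8a, next to C8–OMe); only C2=C3 is then missing.
- Forward: ring A is elaborated from 2,4,6-trihydroxybenzaldehyde (benzylation, Baeyer–Villiger, O-methylation, chloroacetylation, ortho-debenzylation), converted into the phosphorane and O-acylated with the protected ring B acid chloride; ring C is closed last, then the benzyl ethers are removed.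
- Stereochemistry: none, the target is achiral; the 8-OMe versus 6-OMe question is settled by which ring A oxygen carries the ester.

Key step: step 9

Remark: chromen-4-one numbering (O1, C2, C3, C4, C4a, C5–C8, C8a) is used throughout; compounds 1, 6, 9 and 12 are assumed to be purchased.

**Route**

Step 1
Reactants: 1 2,4,6-trihydroxybenzaldehyde
Product: 2 2,4,6-tris(benzyloxy)benzaldehyde
Conditions: BnBr (3.6 equiv), K2CO3, DMF, 60 °C
Reagents that add atoms: benzyl bromide, BrCc1ccccc1
Why: Williamson etherification of all three phenols, in which the formyl group lowers the ring nucleophilicity enough to favour O- over C-benzylation and warming with excess halide should also alkylate the two hydrogen-bonded hydroxyls.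

Step 2
Reactants: 2 2,4,6-tris(benzyloxy)benzaldehyde
Product: 4 2,4,6-tris(benzyloxy)phenol, via aryl formate 3 (not isolated)
Conditions: mCPBA (1.2 equiv), CH2Cl2, 0 °C → rt; then K2CO3 (cat.), MeOH, rt, N2
Reagents that add atoms: 3-chloroperoxybenzoic acid (mCPBA), OOC(=O)c1cccc(Cl)c1
Why: Baeyer–Villiger oxidation of an electron-rich benzaldehyde, in which the trialkoxyaryl group migrates to give the formate that mild methanolysis cleaves, turning the formyl-bearing carbon into the future C8 oxygen.

Step 3
Reactants: 4 2,4,6-tris(benzyloxy)phenol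
Product: 5 1,3,5-tris(benzyloxy)-2-methoxybenzene
Conditions: MeI, K2CO3, acetone, reflux, N2
Reagents that add atoms: iodomethane, CI
Why: Williamson O-methylation of the air-sensitive phenol, which fixes the C8 methoxy group and gives a symmetric tetraether whose two unsubstituted ring positions are equivalent.

Step 4
Reactants: 5 1,3,5-tris(benzyloxy)-2-methoxybenzene; 6 chloroacetyl chloride
Product: 7 2-chloro-1-[2,4,6-tris(benzyloxy)-3-methoxyphenyl]ethan-1-one
Conditions: SnCl4 (1.2 equiv), CH2Cl2, −40 → −10 °C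
Reagents that add atoms: none
Why: Friedel–Crafts acylation of a highly activated arene at one of two equivalent positions, so only one monoketone can form and the acyl group stops a second acylation; the chloroacetyl unit delivers C4, C3 and the leaving group for phosphorus without any halogenation of the electron-rich ring.

Step 5
Reactants: 7 2-chloro-1-[2,4,6-tris(benzyloxy)-3-methoxyphenyl]ethan-1-one
Product: 8 1-[4,6-bis(benzyloxy)-2-hydroxy-3-methoxyphenyl]-2-chloroethan-1-one
Conditions: BCl3 (1.1 equiv), CH2Cl2, −78 °C; then H2O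
Reagents that add atoms: none
Why: Chelation-controlled Lewis-acid dealkylation ortho to the ketone, expected at the benzyl ether buttressed between the carbonyl and the methoxy group (twisted out of plane, more basic, strain relieved on cleavage) as in the known ortho-dealkylation of 2,3,4,6-tetraalkoxyaryl ketones, while the para ether lacks chelation assistance.

Step 6
Reactants: 8 1-[4,6-bis(benzyloxy)-2-hydroxy-3-methoxyphenyl]-2-chloroethan-1-one; 9 triphenylphosphine
Product: 11 1-[4,6-bis(benzyloxy)-2-hydroxy-3-methoxyphenyl]-2-(triphenyl-λ5-phosphanylidene)ethan-1-one, via phosphonium chloride 10 (not isolated)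
Conditions: MeCN, 70 °C; then aq. Na2CO3, CH2Cl2, rt
Reagents that add atoms: none
Why: SN2 quaternisation of the phosphine by the phenacyl chloride followed by deprotonation of the acidic phosphonium methylene gives the ketone-stabilised ylide; the non-basic phosphine should not trigger benzofuranone formation and the weak base leaves the phenol protonated.

Step 7
Reactants: 12 2-hydroxy-4,5-dimethoxybenzoic acid
Product: 14 2-(benzyloxy)-4,5-dimethoxybenzoic acid, via benzyl ester 13 (not isolated)
Conditions: BnBr (2.4 equiv), K2CO3, DMF, 60 °C; then aq. NaOH, MeOH, 60 °C; then HCl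
Reagents that add atoms: benzyl bromide, BrCc1ccccc1
Why: Williamson benzylation of phenol and carboxylate followed by saponification, which cleaves only the benzyl ester and leaves the aryl benzyl ether that masks the 2'-hydroxyl.

Step 8
Reactants: 14 2-(benzyloxy)-4,5-dimethoxybenzoic acid; 11 1-[4,6-bis(benzyloxy)-2-hydroxy-3-methoxyphenyl]-2-(triphenyl-λ5-phosphanylidene)ethan-1-one
Product: 16 3,5-bis(benzyloxy)-2-methoxy-6-[(triphenyl-λ5-phosphanylidene)acetyl]phenyl 2-(benzyloxy)-4,5-dimethoxybenzoate, via acid chloride 15 (not isolated)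
Conditions: (COCl)2, DMF (cat.), CH2Cl2, rt, evaporate; then 11, pyridine (3 equiv), CH2Cl2, 0 °C → rt
Reagents that add atoms: none
Why: Acid chloride formation and pyridine-mediated O-acylation of the phenol (esterification), which forms the O1–C2 bond; the acyl-stabilised ylide carbon is a poor nucleophile, and keeping the mixture at or below room temperature should allow the ester ylide to be isolated before it cyclises.

Step 9
Reactants: 16 3,5-bis(benzyloxy)-2-methoxy-6-[(triphenyl-λ5-phosphanylidene)acetyl]phenyl 2-(benzyloxy)-4,5-dimethoxybenzoate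
Product: 17 5,7-bis(benzyloxy)-2-[2-(benzyloxy)-4,5-dimethoxyphenyl]-8-methoxy-4H-chromen-4-one
Conditions: toluene, 110 °C, N2
Reagents that add atoms: none
Why: Intramolecular Wittig olefination of an ester carbonyl: on heating, the ylide carbon (C3) adds to the neighbouring aroyloxy carbonyl (C2) and the oxaphosphetane collapses irreversibly to Ph3PO and the C2=C3 bond, the closest known reaction type being the thermal cyclisation of (2-acyloxyphenacylidene)triphenylphosphoranes to 2-substituted chromones. Ring C closes in a 6-exo-trig mode, the attacked carbonyl oxygen lying outside the forming pyranone ring. No stereocentre is created. The step needs chemoselectivity for olefination over O-to-C acyl transfer; this should be secured because the C-acylated ylide with its neighbouring phenol can return to the same tetrahedral adduct whereas loss of Ph3PO is irreversible, and because the neutral, salt-free, base-free medium gives no enolate chemistry. Regiochemistry is already fixed, since the ester sits on the only free ring A oxygen (beside C8–OMe) while O5 and O7 are benzyl ethers, and the neutral medium also rules out Wessely–Moser ring opening.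

Step 10
Reactants: 17 5,7-bis(benzyloxy)-2-[2-(benzyloxy)-4,5-dimethoxyphenyl]-8-methoxy-4H-chromen-4-one
Product: 18 5,7-dihydroxy-2-(2-hydroxy-4,5-dimethoxyphenyl)-8-methoxy-4H-chromen-4-one
Conditions: H2 (1 atm), 10% Pd/C, THF/MeOH, rt
Reagents that add atoms: none
Why: Catalytic hydrogenolysis of the three aryl benzyl ethers, which should be much faster than reduction of the conjugated chromone C2=C3 bond and, being neutral, leaves the three methyl ethers and the 8-methoxy regiochemistry untouched.

**Compound list**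
1 | 2,4,6-trihydroxybenzaldehyde | O=Cc1c(O)cc(O)cc1O | starting material
2 | 2,4,6-tris(benzyloxy)benzaldehyde | O=Cc1c(OCc2ccccc2)cc(OCc2ccccc2)cc1OCc1ccccc1 | intermediate
3 | 2,4,6-tris(benzyloxy)phenyl formate | O=COc1c(OCc2ccccc2)cc(OCc2ccccc2)cc1OCc1ccccc1 | intermediate
4 | 2,4,6-tris(benzyloxy)phenol | Oc1c(OCc2ccccc2)cc(OCc2ccccc2)cc1OCc1ccccc1 | intermediate
5 | 1,3,5-tris(benzyloxy)-2-methoxybenzene | COc1c(OCc2ccccc2)cc(OCc2ccccc2)cc1OCc1ccccc1 | intermediate
6 | chloroacetyl chloride | ClCC(Cl)=O | starting material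
7 | 2-chloro-1-[2,4,6-tris(benzyloxy)-3-methoxyphenyl]ethan-1-one | COc1c(OCc2ccccc2)cc(OCc2ccccc2)c(C(=O)CCl)c1OCc1ccccc1 | intermediate
8 | 1-[4,6-bis(benzyloxy)-2-hydroxy-3-methoxyphenyl]-2-chloroethan-1-one | COc1c(OCc2ccccc2)cc(OCc2ccccc2)c(C(=O)CCl)c1O | intermediate
9 | triphenylphosphine | c1ccc(cc1)P(c1ccccc1)c1ccccc1 | starting material
10 | {2-[4,6-bis(benzyloxy)-2-hydroxy-3-methoxyphenyl]-2-oxoethyl}triphenylphosphonium chloride | COc1c(OCc2ccccc2)cc(OCc2ccccc2)c(C(=O)C[P+](c2ccccc2)(c2ccccc2)c2ccccc2)c1O.[Cl-] | intermediate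
11 | 1-[4,6-bis(benzyloxy)-2-hydroxy-3-methoxyphenyl]-2-(triphenyl-λ5-phosphanylidene)ethan-1-one | COc1c(OCc2ccccc2)cc(OCc2ccccc2)c(C(=O)C=P(c2ccccc2)(c2ccccc2)c2ccccc2)c1O | intermediate
12 | 2-hydroxy-4,5-dimethoxybenzoic acid | COc1cc(O)c(C(=O)O)cc1OC | starting material
13 | benzyl 2-(benzyloxy)-4,5-dimethoxybenzoate | COc1cc(OCc2ccccc2)c(C(=O)OCc2ccccc2)cc1OC | intermediate
14 | 2-(benzyloxy)-4,5-dimethoxybenzoic acid | COc1cc(OCc2ccccc2)c(C(=O)O)cc1OC | intermediate
15 | 2-(benzyloxy)-4,5-dimethoxybenzoyl chloride | COc1cc(OCc2ccccc2)c(C(Cl)=O)cc1OC | intermediate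
16 | 3,5-bis(benzyloxy)-2-methoxy-6-[(triphenyl-λ5-phosphanylidene)acetyl]phenyl 2-(benzyloxy)-4,5-dimethoxybenzoate | COc1c(OCc2ccccc2)cc(OCc2ccccc2)c(C(=O)C=P(c2ccccc2)(c2ccccc2)c2ccccc2)c1OC(=O)c1cc(OC)c(OC)cc1OCc1ccccc1 | intermediate
17 | 5,7-bis(benzyloxy)-2-[2-(benzyloxy)-4,5-dimethoxyphenyl]-8-methoxy-4H-chromen-4-one | COc1cc(OCc2ccccc2)c(-c2cc(=O)c3c(OCc4ccccc4)cc(OCc4ccccc4)c(OC)c3o2)cc1OC | intermediate
18 | 5,7-dihydroxy-2-(2-hydroxy-4,5-dimethoxyphenyl)-8-methoxy-4H-chromen-4-one (CNP0497620.0) | COc1cc(O)c(-c2cc(=O)c3c(O)cc(O)c(OC)c3o2)cc1OC | target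

**Count**
Total steps: 10. Longest linear sequence: 9 (steps 1–6, 8, 9, 10); the ring B branch is step 7.

**Steps most likely to fail, with fallbacks**

Step 5. The Lewis acid may fail to discriminate between the two ortho benzyl ethers (loss of the O6 benzyl group, or of both), and the released benzyl chloride may C-benzylate the electron-rich ring. The fallback places the free phenol before the ketone, so that no choice between two ethers arises. It sets out from 2, whose two ortho ethers are equivalent. MgBr2·OEt2 (toluene/Et2O, reflux) should remove one of them to give 4,6-bis(benzyloxy)-2-hydroxybenzaldehyde F1. MOMCl/iPr2NEt gives 2,4-bis(benzyloxy)-6-(methoxymethoxy)benzaldehyde F2. NaHCO3-buffered mCPBA gives 2,4-bis(benzyloxy)-6-(methoxymethoxy)phenyl formate F3, which K2CO3/MeOH converts into 2,4-bis(benzyloxy)-6-(methoxymethoxy)phenol F4. MeI/K2CO3 gives 1,5-bis(benzyloxy)-2-methoxy-3-(methoxymethoxy)benzene F5, and HCl in MeOH removes the acetal to give 3,5-bis(benzyloxy)-2-methoxyphenol F6. EtMgBr turns this into bromomagnesium 3,5-bis(benzyloxy)-2-methoxyphenoxide F7, and its reaction with 6 in toluene is an ortho-specific C-acylation of a magnesium phenoxide. Because the other ortho position carries the methoxy group, this can only give 8, where the route is rejoined.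

Step 9. The ylide may transfer the aroyl group from oxygen to carbon without olefination, or decompose on prolonged heating because addition to an electron-rich, ortho-substituted aroyl ester is slow. The fallback closes ring C from a 1,3-diketone (Baker–Venkataraman sequence). It sets out from 8: Zn dust in AcOH removes the chlorine to give 1-[4,6-bis(benzyloxy)-2-hydroxy-3-methoxyphenyl]ethan-1-one F10. Acylation with 15 in pyridine gives 2-acetyl-3,5-bis(benzyloxy)-6-methoxyphenyl 2-(benzyloxy)-4,5-dimethoxybenzoate F11. KOH in pyridine at 50 °C rearranges it to 1-[4,6-bis(benzyloxy)-2-hydroxy-3-methoxyphenyl]-3-[2-(benzyloxy)-4,5-dimethoxyphenyl]propane-1,3-dione F12. Cyclodehydration with catalytic TsOH in toluene at 80 °C gives 17, where the route is rejoined. Since O5 stays benzylated, the dione can close only through the hydroxyl next to the methoxy group.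

Step 8. Acylation may occur at the ylide carbon instead of at the hindered, hydrogen-bonded phenol, or the ester may partly cyclise before isolation. The fallback makes the ester before phosphorus is introduced. It sets out from 8: acylation with 15 (pyridine, cat. DMAP, CH2Cl2, 0 °C) should give 3,5-bis(benzyloxy)-2-(chloroacetyl)-6-methoxyphenyl 2-(benzyloxy)-4,5-dimethoxybenzoate F8. Reaction with 9 in MeCN at 50 °C gives {2-[4,6-bis(benzyloxy)-2-{[2-(benzyloxy)-4,5-dimethoxybenzoyl]oxy}-3-methoxyphenyl]-2-oxoethyl}triphenylphosphonium chloride F9. Brief treatment with aqueous NaHCO3/CH2Cl2 at 0 °C deprotonates it to 16, where the route is rejoined.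

**Further compounds**
F1 | step 5 | 4,6-bis(benzyloxy)-2-hydroxybenzaldehyde | O=Cc1c(O)cc(OCc2ccccc2)cc1OCc1ccccc1
F2 | step 5 | 2,4-bis(benzyloxy)-6-(methoxymethoxy)benzaldehyde | COCOc1cc(OCc2ccccc2)cc(OCc2ccccc2)c1C=O
F3 | step 5 | 2,4-bis(benzyloxy)-6-(methoxymethoxy)phenyl formate | COCOc1cc(OCc2ccccc2)cc(OCc2ccccc2)c1OC=O
F4 | step 5 | 2,4-bis(benzyloxy)-6-(methoxymethoxy)phenol | COCOc1cc(OCc2ccccc2)cc(OCc2ccccc2)c1O
F5 | step 5 | 1,5-bis(benzyloxy)-2-methoxy-3-(methoxymethoxy)benzene | COCOc1cc(OCc2ccccc2)cc(OCc2ccccc2)c1OC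
F6 | step 5 | 3,5-bis(benzyloxy)-2-methoxyphenol | COc1c(O)cc(OCc2ccccc2)cc1OCc1ccccc1
F7 | step 5 | bromomagnesium 3,5-bis(benzyloxy)-2-methoxyphenoxide | COc1c(O[Mg]Br)cc(OCc2ccccc2)cc1OCc1ccccc1
F8 | step 8 | 3,5-bis(benzyloxy)-2-(chloroacetyl)-6-methoxyphenyl 2-(benzyloxy)-4,5-dimethoxybenzoate | COc1c(OCc2ccccc2)cc(OCc2ccccc2)c(C(=O)CCl)c1OC(=O)c1cc(OC)c(OC)cc1OCc1ccccc1
F9 | step 8 | {2-[4,6-bis(benzyloxy)-2-{[2-(benzyloxy)-4,5-dimethoxybenzoyl]oxy}-3-methoxyphenyl]-2-oxoethyl}triphenylphosphonium chloride | COc1c(OCc2ccccc2)cc(OCc2ccccc2)c(C(=O)C[P+](c2ccccc2)(c2ccccc2)c2ccccc2)c1OC(=O)c1cc(OC)c(OC)cc1OCc1ccccc1.[Cl-]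
F10 | step 9 | 1-[4,6-bis(benzyloxy)-2-hydroxy-3-methoxyphenyl]ethan-1-one | COc1c(OCc2ccccc2)cc(OCc2ccccc2)c(C(C)=O)c1O
F11 | step 9 | 2-acetyl-3,5-bis(benzyloxy)-6-methoxyphenyl 2-(benzyloxy)-4,5-dimethoxybenzoate | COc1c(OCc2ccccc2)cc(OCc2ccccc2)c(C(C)=O)c1OC(=O)c1cc(OC)c(OC)cc1OCc1ccccc1
F12 | step 9 | 1-[4,6-bis(benzyloxy)-2-hydroxy-3-methoxyphenyl]-3-[2-(benzyloxy)-4,5-dimethoxyphenyl]propane-1,3-dione | COc1c(OCc2ccccc2)cc(OCc2ccccc2)c(C(=O)CC(=O)c2cc(OC)c(OC)cc2OCc2ccccc2)c1O
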